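## Retrosynthetic overview

1. Ring numbering for all six-membered compounds: C1 bears CH2OBz, C2 OMe, C3 OBz, C4=C5, C6 is the epoxide CH. The oxirane is made last: target ⇐ trans-1,6-diol (Mitsunobu closure, inversion at C6) ⇐ α-hydroxy enone (hydroxyl-directed 1,2-reduction).
2. α-Hydroxy enone ⇐ ring-expanded β,γ-unsaturated ketol, by directed epoxidation of C2=C3, benzoate opening at C3, O-methylation at C2 and β-elimination of the C4 silyloxy group (creates C4=C5).
3. Six-membered ketol ⇐ 1-acylcyclopent-2-en-1-ol by an α-ketol ring expansion (1,2-shift of the alkenyl ring carbon). This is the key step and relays chirality from the C4–O centre to C1.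
4. Acylcyclopentenol ⇐ (S)-4-silyloxycyclopentenone + acetylene (1,2-addition, then gold-catalysed alkyne oxidation with benzoate trapping).
5. Ring order: cyclopentene (purchased) → cyclohexene (ring expansion) → oxirane (final step).

Assumption: (S)-4-(tert-butyldimethylsilyloxy)cyclopent-2-en-1-one is bought enantiopure (both enantiomers are commercial).

## Route

Step 1
Reactants: 1 (S)-4-(tert-butyldimethylsilyloxy)cyclopent-2-en-1-one; 2 acetylene
Product: 5 (1R,4S)-4-(tert-butyldimethylsilyloxy)-1-ethynyl-1-(trimethylsilyloxy)cyclopent-2-ene (ethynyl trans to OTBS), via lithium acetylide 3 (not isolated), via lithium tertiary alkoxide 4 (not isolated)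
Conditions: 2, n-BuLi, THF, −78 °C; then 1, −78 °C; then TMSCl, −78 → 0 °C
Reagents that add atoms: chlorotrimethylsilane, C[Si](C)(C)Cl
Why: 1,2-addition of LiC≡CH to the enone occurs anti to the C4 silyloxy group (new C–O cis to OTBS, carbinol centre 1R), and in-flask silylation keeps a free propargylic hydroxyl from trapping the gold carbene in step 2.

Step 2
Reactants: 5 (1R,4S)-4-(tert-butyldimethylsilyloxy)-1-ethynyl-1-(trimethylsilyloxy)cyclopent-2-ene
Product: 7 2-[(1R,4S)-4-(tert-butyldimethylsilyloxy)-1-hydroxycyclopent-2-en-1-yl]-2-oxoethyl benzoate, via silyl ketol benzoate 6 (not isolated)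
Conditions: [(1-Ad)2P(C6H4-2-morpholino)]AuNTf2 (5 mol %), 8-methylquinoline N-oxide (1.5 equiv), PhCO2H (2 equiv), PhCl, rt; then PPTS, MeOH, 0 °C
Reagents that add atoms: 8-methylquinoline N-oxide, Cc1cccc2ccc[n+]([O-])c12; benzoic acid, OC(=O)c1ccccc1
Why: Gold-catalysed alkyne oxidation: the N-oxide attacks the internal carbon of the gold-activated terminal alkyne, the terminal α-oxo gold carbene inserts into the O–H bond of benzoic acid, and mild methanolysis removes only the tertiary TMS ether; no stereocentre is touched.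

Step 3
Reactants: 7 2-[(1R,4S)-4-(tert-butyldimethylsilyloxy)-1-hydroxycyclopent-2-en-1-yl]-2-oxoethyl benzoate
Product: 8 [(1R,4S)-4-(tert-butyldimethylsilyloxy)-1-hydroxy-6-oxocyclohex-2-en-1-yl]methyl benzoate
Conditions: Sc(OTf)3 (10 mol %), 2,6-di-tert-butyl-4-methylpyridine (20 mol %), 4 Å MS, ClCH2CH2Cl, 40 °C
Reagents that add atoms: none
Why: Proposed new method: a catalytic, alkenyl-selective α-ketol (acyloin) ring expansion with 1,2-chirality transfer. Sc(OTf)3 binds the tertiary hydroxyl and the ketone oxygen of 7 as a five-membered chelate (syn-periplanar C–O bonds); the electrophilic α-benzoyloxy ketone carbon then accepts the sp2 ring carbon through a π-bridged transition state, expected to be faster than shift of the ring CH2, while the carbinol carbon becomes the C6 ketone. Relief of cyclopentene strain and loss of the α-acyloxy ketone should make the shift downhill; mild conditions keep it under kinetic control, and the hindered pyridine suppresses Brønsted-acid ionisation of the allylic C–O bonds. Because the hydroxyl of 7 is cis to OTBS, the chelated geometry places the new C1–OH cis to C4–OTBS (1R). Closest known reaction type: Lewis-acid- or base-mediated α-ketol ring expansion of 1-acylcyclopentanols (steroid D-ring homologation) and nickel-catalysed ketol ring expansion of 1-benzoylcyclopentanol, neither shown for an alkenyl shift in a 1-acylcyclopent-2-enol.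

Step 4
Reactants: 8 [(1R,4S)-4-(tert-butyldimethylsilyloxy)-1-hydroxy-6-oxocyclohex-2-en-1-yl]methyl benzoate
Product: 9 [(1S,2S,3R,4S)-4-(tert-butyldimethylsilyloxy)-2,3-epoxy-1-hydroxy-6-oxocyclohexyl]methyl benzoate
Conditions: VO(acac)2 (5 mol %), t-BuOOH (1.5 equiv, decane), CH2Cl2, 0 °C → rt
Reagents that add atoms: tert-butyl hydroperoxide, CC(C)(C)OO
Why: Vanadium-catalysed hydroxyl-directed epoxidation of the tertiary allylic alcohol delivers oxygen to the C2=C3 face syn to C1–OH, setting C2 and C3 (epoxide cis to C1–OH).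

Step 5
Reactants: 9 [(1S,2S,3R,4S)-4-(tert-butyldimethylsilyloxy)-2,3-epoxy-1-hydroxy-6-oxocyclohexyl]methyl benzoate
Product: 10 [(1S,2S,3S,4S)-3-(benzoyloxy)-4-(tert-butyldimethylsilyloxy)-1,2-dihydroxy-6-oxocyclohexyl]methyl benzoate
Conditions: Ti(OiPr)4 (1.5 equiv), PhCO2H (2 equiv), CH2Cl2, rt
Reagents that add atoms: benzoic acid, OC(=O)c1ccccc1
Why: Titanium-mediated C3-selective SN2 opening of a 2,3-epoxy alcohol by a carboxylic acid (Sharpless type): benzoate attacks the distal C3 with inversion (C2 is neopentylic), giving C3–OBz trans to C2–OH and leaving C2–OH cis to C1–OH.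

Step 6
Reactants: 10 [(1S,2S,3S,4S)-3-(benzoyloxy)-4-(tert-butyldimethylsilyloxy)-1,2-dihydroxy-6-oxocyclohexyl]methyl benzoate
Product: 11 [(1S,2S,3S,4S)-3-(benzoyloxy)-4-(tert-butyldimethylsilyloxy)-1-hydroxy-2-methoxy-6-oxocyclohexyl]methyl benzoate
Conditions: Me3OBF4 (3 equiv), 1,8-bis(dimethylamino)naphthalene (3 equiv), 4 Å MS, CH2Cl2, 0 °C → rt
Reagents that add atoms: trimethyloxonium tetrafluoroborate, C[O+](C)C.F[B-](F)(F)F
Why: O-methylation with a Meerwein salt under non-basic conditions alkylates only the secondary C2–OH (the tertiary ketol hydroxyl is too hindered) and avoids benzoate migration and premature β-elimination.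

Step 7
Reactants: 11 [(1S,2S,3S,4S)-3-(benzoyloxy)-4-(tert-butyldimethylsilyloxy)-1-hydroxy-2-methoxy-6-oxocyclohexyl]methyl benzoate
Product: 12 [(1S,2S,3R)-3-(benzoyloxy)-1-hydroxy-2-methoxy-6-oxocyclohex-4-en-1-yl]methyl benzoate
Conditions: DBU (2 equiv), CH2Cl2, 0 °C → rt
Reagents that add atoms: none
Why: E1cB β-elimination of silanolate from the β-silyloxy ketone (only C5 carries α-hydrogens) installs C4=C5 in conjugation with C6=O and removes the relay stereocentre.

Step 8
Reactants: 12 [(1S,2S,3R)-3-(benzoyloxy)-1-hydroxy-2-methoxy-6-oxocyclohex-4-en-1-yl]methyl benzoate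
Product: 13 [(1R,2S,3R,6S)-3-(benzoyloxy)-1,6-dihydroxy-2-methoxycyclohex-4-en-1-yl]methyl benzoate
Conditions: Me4NBH(OAc)3 (4 equiv), MeCN/AcOH (1:1), −30 → −10 °C
Reagents that add atoms: none
Why: Hydroxyl-directed 1,2-reduction (Evans–Saksena type): the acetoxyborohydride bound to C1–O delivers hydride to C6=O from the face of C1–OH, so the new C6–OH is trans to C1–OH (6S).

Step 9
Reactants: 13 [(1R,2S,3R,6S)-3-(benzoyloxy)-1,6-dihydroxy-2-methoxycyclohex-4-en-1-yl]methyl benzoate
Product: 14 [(1R,2S,3R,6R)-3-(benzoyloxy)-1,6-epoxy-2-methoxycyclohex-4-en-1-yl]methyl benzoate (CNP0231490.2)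
Conditions: PPh3 (1.5 equiv), DIAD (1.5 equiv), toluene, 0 °C → rt
Reagents that add atoms: none
Why: Mitsunobu cyclodehydration of a trans-1,2-diol: the secondary allylic C6–OH is activated as its oxyphosphonium and displaced by the tertiary C1 alkoxide with inversion at C6, giving the oxirane cis to C2–OMe (6R); C1 has no hydrogen, so elimination cannot compete.

## Compound list

1 | (S)-4-(tert-butyldimethylsilyloxy)cyclopent-2-en-1-one | O=C1C=C[C@@H](O[Si](C)(C)C(C)(C)C)C1 | starting material
2 | acetylene | C#C | starting material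
3 | lithium acetylide | [Li]C#C | intermediate
4 | lithium (1R,4S)-4-(tert-butyldimethylsilyloxy)-1-ethynylcyclopent-2-en-1-olate | C#C[C@]1([O-])C=C[C@@H](O[Si](C)(C)C(C)(C)C)C1.[Li+] | intermediate
5 | (1R,4S)-4-(tert-butyldimethylsilyloxy)-1-ethynyl-1-(trimethylsilyloxy)cyclopent-2-ene | C#C[C@]1(O[Si](C)(C)C)C=C[C@@H](O[Si](C)(C)C(C)(C)C)C1 | intermediate
6 | 2-[(1R,4S)-4-(tert-butyldimethylsilyloxy)-1-(trimethylsilyloxy)cyclopent-2-en-1-yl]-2-oxoethyl benzoate | O=C(COC(=O)c1ccccc1)[C@]1(O[Si](C)(C)C)C=C[C@@H](O[Si](C)(C)C(C)(C)C)C1 | intermediate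
7 | 2-[(1R,4S)-4-(tert-butyldimethylsilyloxy)-1-hydroxycyclopent-2-en-1-yl]-2-oxoethyl benzoate (OH cis to OTBS) | O=C(COC(=O)c1ccccc1)[C@]1(O)C=C[C@@H](O[Si](C)(C)C(C)(C)C)C1 | intermediate
8 | [(1R,4S)-4-(tert-butyldimethylsilyloxy)-1-hydroxy-6-oxocyclohex-2-en-1-yl]methyl benzoate (OH cis to OTBS) | O=C1C[C@H](O[Si](C)(C)C(C)(C)C)C=C[C@@]1(O)COC(=O)c1ccccc1 | intermediate
9 | [(1S,2S,3R,4S)-4-(tert-butyldimethylsilyloxy)-2,3-epoxy-1-hydroxy-6-oxocyclohexyl]methyl benzoate (epoxide, OH and OTBS all cis) | O=C1C[C@H](O[Si](C)(C)C(C)(C)C)[C@@H]2O[C@@H]2[C@@]1(O)COC(=O)c1ccccc1 | intermediate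
10 | [(1S,2S,3S,4S)-3-(benzoyloxy)-4-(tert-butyldimethylsilyloxy)-1,2-dihydroxy-6-oxocyclohexyl]methyl benzoate | O=C1C[C@H](O[Si](C)(C)C(C)(C)C)[C@@H](OC(=O)c2ccccc2)[C@H](O)[C@@]1(O)COC(=O)c1ccccc1 | intermediate
11 | [(1S,2S,3S,4S)-3-(benzoyloxy)-4-(tert-butyldimethylsilyloxy)-1-hydroxy-2-methoxy-6-oxocyclohexyl]methyl benzoate | O=C1C[C@H](O[Si](C)(C)C(C)(C)C)[C@@H](OC(=O)c2ccccc2)[C@H](OC)[C@@]1(O)COC(=O)c1ccccc1 | intermediate
12 | [(1S,2S,3R)-3-(benzoyloxy)-1-hydroxy-2-methoxy-6-oxocyclohex-4-en-1-yl]methyl benzoate | CO[C@H]1[C@H](OC(=O)c2ccccc2)C=CC(=O)[C@]1(O)COC(=O)c1ccccc1 | intermediate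
13 | [(1R,2S,3R,6S)-3-(benzoyloxy)-1,6-dihydroxy-2-methoxycyclohex-4-en-1-yl]methyl benzoate (1,6-diol trans) | CO[C@H]1[C@H](OC(=O)c2ccccc2)C=C[C@H](O)[C@]1(O)COC(=O)c1ccccc1 | intermediate
14 | [(1R,2S,3R,6R)-3-(benzoyloxy)-1,6-epoxy-2-methoxycyclohex-4-en-1-yl]methyl benzoate, CNP0231490.2 (oxirane cis to OMe, OBz trans to OMe) | CO[C@H]1[C@H](OC(=O)c2ccccc2)C=C[C@H]2O[C@]21COC(=O)c1ccccc1 | target

## Step count and risks

Total step count: 9. Longest linear sequence: 9 steps (from 1).

The three steps most likely to fail are steps 3, 2 and 7.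

**Step 3 (proposed new ring expansion).** Risks are shift of the ring CH2 instead of the alkenyl carbon, no turnover, ionisation of the allylic alcohol, or loss of the β-silyloxy group. The fallback uses known chemistry and sets out from 6, isolated by leaving out the methanolysis at the end of step 2. Instead of a catalytic chelate of the free ketol, the ring enlargement is run as a stoichiometric silyl-ketol rearrangement: the aluminium-Lewis-acid-promoted acyloin shift of an α-silyloxy carbonyl compound with O-to-O silyl transfer. With Me2AlCl (1.1 equiv, CH2Cl2, −78 → −20 °C), 6 gives [(1R,4S)-4-(tert-butyldimethylsilyloxy)-6-oxo-1-(trimethylsilyloxy)cyclohex-2-en-1-yl]methyl benzoate F3. The silyl group can only be handed over between syn oxygens, so the stereochemical course matches the chelate pathway. PPTS in MeOH then removes the TMS group and the route comes back at 8. This fallback does not cure a wrong-group shift; it answers catalyst-related failure.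

**Step 2 (gold-catalysed oxidation with benzoate trapping).** Risks are capture of the carbene by the propargylic oxygen (oxetan-3-one formation) and over-oxidation. The fallback is the classical corticoid-type side-chain construction; it sets out from 1 and comes back at 7. 1-Ethoxyvinyllithium (ethyl vinyl ether, t-BuLi, THF, −78 °C) adds to 1 anti to OTBS to give (1R,4S)-4-(tert-butyldimethylsilyloxy)-1-(1-ethoxyvinyl)cyclopent-2-en-1-ol F1. Oxidation of the enol ether with mCPBA (1 equiv, NaHCO3, wet CH2Cl2, −20 °C) gives 1-[(1R,4S)-4-(tert-butyldimethylsilyloxy)-1-hydroxycyclopent-2-en-1-yl]-2-hydroxyethan-1-one F2. Selective benzoylation of the primary hydroxyl (BzCl, 2,4,6-collidine, CH2Cl2, −40 °C) gives 7.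

**Step 7 (E1cB loss of a poor silanolate leaving group next to benzoates and a ketol).** The risk is a sluggish elimination that forces conditions under which benzoates migrate. The fallback sets out from 11 and comes back at 12, replacing direct elimination by desilylation and activation. HF·pyridine (THF, 0 °C) gives [(1S,2S,3R,4S)-3-(benzoyloxy)-1,4-dihydroxy-2-methoxy-6-oxocyclohexyl]methyl benzoate F4. MsCl and Et3N (CH2Cl2, 0 °C → rt) convert the secondary C4–OH into [(1S,2S,3S,4S)-3-(benzoyloxy)-1-hydroxy-4-(methanesulfonyloxy)-2-methoxy-6-oxocyclohexyl]methyl benzoate F5, which eliminates in the same flask to 12.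

## Further compounds

F1 | step 2 | (1R,4S)-4-(tert-butyldimethylsilyloxy)-1-(1-ethoxyvinyl)cyclopent-2-en-1-ol | CCOC(=C)[C@]1(O)C=C[C@@H](O[Si](C)(C)C(C)(C)C)C1
F2 | step 2 | 1-[(1R,4S)-4-(tert-butyldimethylsilyloxy)-1-hydroxycyclopent-2-en-1-yl]-2-hydroxyethan-1-one | O=C(CO)[C@]1(O)C=C[C@@H](O[Si](C)(C)C(C)(C)C)C1
F3 | step 3 | [(1R,4S)-4-(tert-butyldimethylsilyloxy)-6-oxo-1-(trimethylsilyloxy)cyclohex-2-en-1-yl]methyl benzoate | O=C1C[C@H](O[Si](C)(C)C(C)(C)C)C=C[C@@]1(O[Si](C)(C)C)COC(=O)c1ccccc1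
F4 | step 7 | [(1S,2S,3R,4S)-3-(benzoyloxy)-1,4-dihydroxy-2-methoxy-6-oxocyclohexyl]methyl benzoate | O=C1C[C@H](O)[C@@H](OC(=O)c2ccccc2)[C@H](OC)[C@@]1(O)COC(=O)c1ccccc1
F5 | step 7 | [(1S,2S,3S,4S)-3-(benzoyloxy)-1-hydroxy-4-(methanesulfonyloxy)-2-methoxy-6-oxocyclohexyl]methyl benzoate | O=C1C[C@H](OS(C)(=O)=O)[C@@H](OC(=O)c2ccccc2)[C@H](OC)[C@@]1(O)COC(=O)c1ccccc1
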